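**Strategy.** Ring C is disconnected at C2–C3. The key step is an enantioselective intramolecular C–H insertion: a dirhodium carbenoid generated at C3 from an aryl diazomethyl ketone (C4 carbonyl on ring A) inserts into one of the two enantiotopic benzylic hydrogens of the O1–CH2–aryl ether, closing the pyranone ring and setting C2 in one operation. It exploits the hydridic C2–H bond, activated by the O1 lone pair and the electron-rich ring B, and its 1,6 relationship to C3. The precursor is a fully silylated 2-(3,4-disiloxybenzyloxy)-6-siloxyphenyl diazomethyl ketone carrying the hydrated geranyl chain. Substrate-controlled trans hydroxylation at C3 and global desilylation finish the synthesis.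

Key step: step 10

Remarks: flavonoid numbering is used (O1, C2, C3, C4, C4a, C5 to C8, C8a; ring A benzo, ring B catechol, ring C pyranone). TBSO = tert-butyldimethylsilyloxy, TIPSO = triisopropylsilyloxy. The sense of induction of Rh2(BSP)4 on this substrate cannot be predicted with certainty; it is to be established on the first run, and the catalyst enantiomer that gives 2S is used in step 10.

**Step 1**
Reactants: 1 geraniol
Product: 3 (2E)-3,7-dimethyloct-2-ene-1,7-diol, via organomercurial 2 (not isolated)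
Conditions: Hg(OAc)2, THF/H2O, 0 °C to rt; then NaBH4, aq. NaOH, 0 °C
Reagents that add atoms: water, O
Why: Oxymercuration–demercuration (Markovnikov hydration): Hg(OAc)2 attacks the more electron-rich 6,7-alkene (the 2,3-alkene is deactivated by the allylic hydroxyl), water opens the mercurinium ion at the tertiary carbon and NaBH4 replaces mercury by hydrogen; the 2E alkene is untouched.

**Step 2**
Reactants: 3 (2E)-3,7-dimethyloct-2-ene-1,7-diol
Product: 4 (6E)-8-bromo-2,6-dimethyloct-6-en-2-ol
Conditions: N-bromosuccinimide, Me2S, CH2Cl2, −20 to 0 °C; used without storage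
Reagents that add atoms: N-bromosuccinimide, O=C1CCC(=O)N1Br
Why: Corey–Kim bromination: the sulfonium reagent activates only the primary allylic hydroxyl, which bromide displaces directly (no allylic transposition, E geometry kept), while the tertiary alcohol does not react.

**Step 3**
Reactants: 4 (6E)-8-bromo-2,6-dimethyloct-6-en-2-ol; 5 2,4,6-trihydroxyacetophenone (dried, in excess)
Product: 6 1-{2,4,6-trihydroxy-3-[(2E)-7-hydroxy-3,7-dimethyloct-2-en-1-yl]phenyl}ethanone
Conditions: DBU, THF, 0 °C to rt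
Reagents that add atoms: none
Why: Nuclear C-alkylation of the ambident phloroacetophenone anion by a soft allylic bromide (known C-prenylation and C-geranylation of acylphloroglucinols); the two free ring carbons of 5 are equivalent, so only one regioisomer can form, and excess 5 should limit double alkylation.

**Step 4**
Reactants: 6 C-alkylated triol
Product: 7 1-{2,6-dihydroxy-3-[(2E)-7-hydroxy-3,7-dimethyloct-2-en-1-yl]-4-TIPSO-phenyl}ethanone
Conditions: TIPSCl (1.05 equiv), imidazole, DMF, 0 °C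
Reagents that add atoms: triisopropylsilyl chloride, CC(C)[Si](Cl)(C(C)C)C(C)C
Why: Regioselective silylation: the hydroxyl para to the acetyl group is the only one not locked in a hydrogen bond to the carbonyl and is the most acidic and accessible; the tertiary alcohol is inert to TIPSCl/imidazole.

**Step 5**
Reactants: 8 3,4-dihydroxybenzaldehyde
Product: 9 3,4-bis(TBSO)benzaldehyde
Conditions: TBSCl (2.4 equiv), imidazole, DMF, rt
Reagents that add atoms: tert-butyldimethylsilyl chloride, CC(C)(C)[Si](C)(C)Cl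
Why: Standard silylation of both catechol hydroxyls, chosen so that ring B is unmasked by fluoride together with all other groups at the end.

**Step 6**
Reactants: 9 3,4-bis(TBSO)benzaldehyde
Product: 10 [3,4-bis(TBSO)phenyl]methanol
Conditions: NaBH4, MeOH/THF, 0 °C
Reagents that add atoms: none
Why: Chemoselective hydride reduction of the aldehyde; the aryl silyl ethers should survive the short exposure at 0 °C.

**Step 7**
Reactants: 7 TIPS-protected diol ketone; 10 [3,4-bis(TBSO)phenyl]methanol
Product: 11 1-{6-[3,4-bis(TBSO)benzyloxy]-2-hydroxy-3-[(2E)-7-hydroxy-3,7-dimethyloct-2-en-1-yl]-4-TIPSO-phenyl}ethanone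
Conditions: PPh3, DIAD, THF, 0 °C to rt
Reagents that add atoms: none
Why: Mitsunobu etherification under neutral conditions that spare the aryl silyl ethers; of the two chelated ortho hydroxyls the one next to the ring hydrogen (the future O1) is less hindered than the one flanked by the side chain, the remaining chelated hydroxyl resists a second etherification, and the tertiary alcohol is not activated.

**Step 8**
Reactants: 11 aryl benzyl ether
Product: 12 1-{6-[3,4-bis(TBSO)benzyloxy]-2-TBSO-3-[(2E)-7-TBSO-3,7-dimethyloct-2-en-1-yl]-4-TIPSO-phenyl}ethanone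
Conditions: TBSOTf (3 equiv), 2,6-lutidine, CH2Cl2, −78 to 0 °C
Reagents that add atoms: tert-butyldimethylsilyl trifluoromethanesulfonate, CC(C)(C)[Si](C)(C)OS(=O)(=O)C(F)(F)F
Why: The silyl triflate silylates both the hindered chelated phenol and the tertiary alcohol in one operation, so that no O–H bond is left for the carbenoid and the 5-oxygen carries a group without a C–H bond in 1,6 relationship to C3.

**Step 9**
Reactants: 12 pentasilylated methyl ketone
Product: 15 2-diazo-1-{6-[3,4-bis(TBSO)benzyloxy]-2-TBSO-3-[(2E)-7-TBSO-3,7-dimethyloct-2-en-1-yl]-4-TIPSO-phenyl}ethanone, via lithium enolate 13 (not isolated), via trifluoroacetyl ketone 14 (not isolated)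
Conditions: LiN(SiMe3)2, THF, −78 °C; CF3CO2CH2CF3; 5% aq. HCl work-up, crude; then MsN3, Et3N, H2O (1 equiv), MeCN, rt
Reagents that add atoms: 2,2,2-trifluoroethyl trifluoroacetate, O=C(OCC(F)(F)F)C(F)(F)F (trifluoroacetyl group of 14 only); methanesulfonyl azide, CS(=O)(=O)N=[N+]=[N-] (the two diazo nitrogens of 15)
Why: Detrifluoroacetylative diazo transfer: the kinetic methyl ketone enolate is C-trifluoroacetylated, and the activated 1,3-diketone takes up the diazo group from the sulfonyl azide with loss of the trifluoroacetyl group as the N-sulfonyl amide; all other groups are inert silyl or aryl ethers.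

**Step 10**
Reactants: 15 diazomethyl ketone
Product: 16 (2S)-2-[3,4-bis(TBSO)phenyl]-5-TBSO-6-[(2E)-7-TBSO-3,7-dimethyloct-2-en-1-yl]-7-TIPSO-2,3-dihydro-4H-chromen-4-one
Conditions: Rh2(BSP)4 (dirhodium tetrakis[N-benzenesulfonylprolinate], 1 mol %, enantiomer giving (2S)-16), CH2Cl2, slow addition of 15, 0 °C to rt
Reagents that add atoms: none
Why: Rh2(BSP)4 decomposes the diazoketone to an electrophilic rhodium carbenoid at C3, which inserts into a benzylic C2–H bond through a three-centre, hydride-transfer-like transition state. The closest known reaction type is the chiral dirhodium carboxylate-catalysed intramolecular C–H insertion of 2-alkoxyphenyl diazoketones to chroman-4-ones. Ring C is closed as a six-membered ring by 1,6-insertion (C3 to C2 across C4, C4a, C8a and O1), the only activated C–H within reach. The C2 stereocentre arises by catalyst-controlled discrimination of the two enantiotopic hydrogens of the OCH2 group within the chiral prolinate ligand sphere; 2S is required, which is the same spatial arrangement as 2R in the target. The step needs insertion to outrun oxonium ylide formation at O1 followed by a benzyl 1,2-shift, which should be disfavoured because the O1 lone pair is delocalised into the acylated ring A while the C2–H bond is doubly activated by O1 and by the para-siloxy group of ring B. Other sites are excluded by design: no O–H bond remains, the 5-siloxy group offers no 1,6 C–H bond, and the side-chain alkene on C6 is meta to the acyl carbon and cannot reach C3.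

**Step 11**
Reactants: 16 (2S)-flavanone
Product: 18 (2R,3R)-2-[3,4-bis(TBSO)phenyl]-3-hydroxy-5-TBSO-6-[(2E)-7-TBSO-3,7-dimethyloct-2-en-1-yl]-7-TIPSO-2,3-dihydro-4H-chromen-4-one, via sodium enolate 17 (not isolated)
Conditions: NaN(SiMe3)2, THF, −78 °C; then 2-(phenylsulfonyl)-3-phenyloxaziridine, −78 °C; sat. aq. NH4Cl
Reagents that add atoms: 2-(phenylsulfonyl)-3-phenyloxaziridine, O=S(=O)(c1ccccc1)N1OC1c1ccccc1
Why: Enolate hydroxylation with an N-sulfonyloxaziridine (Davis oxidation): the kinetic sodium enolate (C3=C4) is oxygenated at C3 on the face anti to the adjacent C2 aryl group, which sets 3R trans to C2 (also the thermodynamically preferred diequatorial arrangement); the isolated alkene does not react with the oxaziridine and the low temperature suppresses β-elimination of the O1 aryloxide.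

**Step 12**
Reactants: 18 protected dihydroflavonol
Product: 19 (2R,3R)-2-(3,4-dihydroxyphenyl)-3,5,7-trihydroxy-6-[(2E)-7-hydroxy-3,7-dimethyloct-2-en-1-yl]-2,3-dihydro-4H-chromen-4-one
Conditions: HF·pyridine, pyridine, THF, 0 °C to rt
Reagents that add atoms: none
Why: Fluoride-mediated global desilylation cleaves the four aryl silyl ethers and the tertiary alkyl silyl ether without touching C2 or C3; the buffered, weakly acidic medium avoids both base-induced ring opening of the dihydroflavonol and strong-acid cyclisation of the 5- or 7-hydroxyl onto the side-chain alkene.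

**Compound list**

1 | geraniol, (2E)-3,7-dimethylocta-2,6-dien-1-ol | C/C(=C\CO)CCC=C(C)C | starting material
2 | (2E)-6-(acetoxymercurio)-3,7-dimethyloct-2-ene-1,7-diol (racemic at C6, not isolated) | C/C(=C\CO)CCC([Hg]OC(C)=O)C(C)(C)O | intermediate
3 | (2E)-3,7-dimethyloct-2-ene-1,7-diol | C/C(=C\CO)CCCC(C)(C)O | intermediate
4 | (6E)-8-bromo-2,6-dimethyloct-6-en-2-ol | C/C(=C\CBr)CCCC(C)(C)O | intermediate
5 | 2,4,6-trihydroxyacetophenone | CC(=O)c1c(O)cc(O)cc1O | starting material
6 | 1-{2,4,6-trihydroxy-3-[(2E)-7-hydroxy-3,7-dimethyloct-2-en-1-yl]phenyl}ethanone | C/C(=C\Cc1c(O)cc(O)c(C(C)=O)c1O)CCCC(C)(C)O | intermediate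
7 | 1-{2,6-dihydroxy-3-[(2E)-7-hydroxy-3,7-dimethyloct-2-en-1-yl]-4-(triisopropylsilyloxy)phenyl}ethanone | C/C(=C\Cc1c(O[Si](C(C)C)(C(C)C)C(C)C)cc(O)c(C(C)=O)c1O)CCCC(C)(C)O | intermediate
8 | 3,4-dihydroxybenzaldehyde | O=Cc1ccc(O)c(O)c1 | starting material
9 | 3,4-bis(tert-butyldimethylsilyloxy)benzaldehyde | O=Cc1ccc(O[Si](C)(C)C(C)(C)C)c(O[Si](C)(C)C(C)(C)C)c1 | intermediate
10 | [3,4-bis(tert-butyldimethylsilyloxy)phenyl]methanol | OCc1ccc(O[Si](C)(C)C(C)(C)C)c(O[Si](C)(C)C(C)(C)C)c1 | intermediate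
11 | 1-{6-[3,4-bis(TBSO)benzyloxy]-2-hydroxy-3-[(2E)-7-hydroxy-3,7-dimethyloct-2-en-1-yl]-4-TIPSO-phenyl}ethanone | C/C(=C\Cc1c(O[Si](C(C)C)(C(C)C)C(C)C)cc(OCc2ccc(O[Si](C)(C)C(C)(C)C)c(O[Si](C)(C)C(C)(C)C)c2)c(C(C)=O)c1O)CCCC(C)(C)O | intermediate
12 | 1-{6-[3,4-bis(TBSO)benzyloxy]-2-TBSO-3-[(2E)-7-TBSO-3,7-dimethyloct-2-en-1-yl]-4-TIPSO-phenyl}ethanone | C/C(=C\Cc1c(O[Si](C(C)C)(C(C)C)C(C)C)cc(OCc2ccc(O[Si](C)(C)C(C)(C)C)c(O[Si](C)(C)C(C)(C)C)c2)c(C(C)=O)c1O[Si](C)(C)C(C)(C)C)CCCC(C)(C)O[Si](C)(C)C(C)(C)C | intermediate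
13 | lithium enolate of 12 (not isolated) | [Li+].C/C(=C\Cc1c(O[Si](C(C)C)(C(C)C)C(C)C)cc(OCc2ccc(O[Si](C)(C)C(C)(C)C)c(O[Si](C)(C)C(C)(C)C)c2)c(C(=C)[O-])c1O[Si](C)(C)C(C)(C)C)CCCC(C)(C)O[Si](C)(C)C(C)(C)C | intermediate
14 | 4,4,4-trifluoro-1-aryl-butane-1,3-dione, aryl as in 12 (not isolated) | C/C(=C\Cc1c(O[Si](C(C)C)(C(C)C)C(C)C)cc(OCc2ccc(O[Si](C)(C)C(C)(C)C)c(O[Si](C)(C)C(C)(C)C)c2)c(C(=O)CC(=O)C(F)(F)F)c1O[Si](C)(C)C(C)(C)C)CCCC(C)(C)O[Si](C)(C)C(C)(C)C | intermediate
15 | 2-diazo-1-aryl-ethanone, aryl as in 12 | C/C(=C\Cc1c(O[Si](C(C)C)(C(C)C)C(C)C)cc(OCc2ccc(O[Si](C)(C)C(C)(C)C)c(O[Si](C)(C)C(C)(C)C)c2)c(C(=O)C=[N+]=[N-])c1O[Si](C)(C)C(C)(C)C)CCCC(C)(C)O[Si](C)(C)C(C)(C)C | intermediate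
16 | (2S)-2-[3,4-bis(TBSO)phenyl]-5-TBSO-6-[(2E)-7-TBSO-3,7-dimethyloct-2-en-1-yl]-7-TIPSO-2,3-dihydro-4H-chromen-4-one | C/C(=C\Cc1c(O[Si](C(C)C)(C(C)C)C(C)C)cc2c(c1O[Si](C)(C)C(C)(C)C)C(=O)C[C@@H](c1ccc(O[Si](C)(C)C(C)(C)C)c(O[Si](C)(C)C(C)(C)C)c1)O2)CCCC(C)(C)O[Si](C)(C)C(C)(C)C | intermediate
17 | sodium C3=C4 enolate of 16 (not isolated) | [Na+].C/C(=C\Cc1c(O[Si](C(C)C)(C(C)C)C(C)C)cc2c(c1O[Si](C)(C)C(C)(C)C)C([O-])=C[C@@H](c1ccc(O[Si](C)(C)C(C)(C)C)c(O[Si](C)(C)C(C)(C)C)c1)O2)CCCC(C)(C)O[Si](C)(C)C(C)(C)C | intermediate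
18 | (2R,3R)-2-[3,4-bis(TBSO)phenyl]-3-hydroxy-5-TBSO-6-[(2E)-7-TBSO-3,7-dimethyloct-2-en-1-yl]-7-TIPSO-2,3-dihydro-4H-chromen-4-one | C/C(=C\Cc1c(O[Si](C(C)C)(C(C)C)C(C)C)cc2c(c1O[Si](C)(C)C(C)(C)C)C(=O)[C@H](O)[C@@H](c1ccc(O[Si](C)(C)C(C)(C)C)c(O[Si](C)(C)C(C)(C)C)c1)O2)CCCC(C)(C)O[Si](C)(C)C(C)(C)C | intermediate
19 | (2R,3R)-2-(3,4-dihydroxyphenyl)-3,5,7-trihydroxy-6-[(2E)-7-hydroxy-3,7-dimethyloct-2-en-1-yl]-2,3-dihydro-4H-chromen-4-one | C/C(=C\Cc1c(O)cc2c(c1O)C(=O)[C@H](O)[C@@H](c1ccc(O)c(O)c1)O2)CCCC(C)(C)O | target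

**Step count**

Total: 12 steps. Longest linear sequence: 10 steps (steps 1, 2, 3, 4, 7, 8, 9, 10, 11, 12, from geraniol).

**Steps most likely to fail**

1. Step 10. What may go wrong: insufficient discrimination of the two enantiotopic benzylic hydrogens by the chiral carboxylate, so that the flavanone is formed with low enantiomeric purity. Diversion of part of the carbenoid into oxonium ylide formation at O1 is the second, less likely, loss channel; the fallback does not address it. The fallback sets out from 15 and changes the source of enantiopurity from catalyst-controlled insertion to kinetic resolution. Decomposition of 15 with achiral Rh2(OAc)4 (CH2Cl2, rt) should give the racemic flavanone F1. Noyori-type asymmetric transfer hydrogenation (RuCl[(R,R)-TsDPEN](p-cymene), HCO2H/Et3N, rt, run to just over half conversion) should then reduce the 2R enantiomer, whose carbonyl face anti to the C2 aryl group matches the catalyst, to the (2R,4R)-cis-flavan-4-ol F2, which is removed by chromatography. The unreacted 2S ketone is 16, where the fallback comes back to the route.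

2. Step 11. What may go wrong: β-elimination of the O1 aryloxide from the enolate (ring opening to the chalcone phenoxide and reclosure), which erodes the C2 configuration, or addition of the enolate to the sulfonimine by-product. The fallback sets out from 16 and replaces the basic enolate by a neutral enol ether (Rubottom oxidation). Soft enolisation (TMSOTf, Et3N, CH2Cl2, 0 °C) should give the trimethylsilyl enol ether F3. Dimethyldioxirane (1 equiv, acetone/CH2Cl2, −78 °C), which should attack the electron-rich enol ether far faster than the side-chain alkene and anti to the C2 aryl group, should give the silyloxy epoxide F4. Dilute aqueous citric acid should open it to the 3-hydroxy ketone 18, where the fallback comes back to the route.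

3. Step 7. What may go wrong: poor regioselection between the two chelated ortho hydroxyls, so that the hydroxyl flanked by the side chain is etherified (leading to the 8-substituted series), or double etherification. The fallback sets out from 5 and moves the etherification to a symmetrical stage. Silylation of 5 (TIPSCl, imidazole, DMF, 0 °C) should give 1-[2,6-dihydroxy-4-(triisopropylsilyloxy)phenyl]ethanone F5, in which the two ortho hydroxyls are equivalent. Mitsunobu reaction with 10 (PPh3, DIAD, THF) should give the mono-benzyl ether F6 without any regiochemical question. Its lithium phenoxide F7 (LiOtBu, toluene) should be C-alkylated by 4 at the ring carbon ortho to the phenoxide oxygen, the contact ion pair in the non-polar solvent directing the allylic bromide there, to give 11, where the fallback comes back to the route.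

**Further compounds**

F1 | step 10 | racemic 2-[3,4-bis(TBSO)phenyl]-5-TBSO-6-[(2E)-7-TBSO-3,7-dimethyloct-2-en-1-yl]-7-TIPSO-2,3-dihydro-4H-chromen-4-one | C/C(=C\Cc1c(O[Si](C(C)C)(C(C)C)C(C)C)cc2c(c1O[Si](C)(C)C(C)(C)C)C(=O)CC(c1ccc(O[Si](C)(C)C(C)(C)C)c(O[Si](C)(C)C(C)(C)C)c1)O2)CCCC(C)(C)O[Si](C)(C)C(C)(C)C
F2 | step 10 | (2R,4R)-2-[3,4-bis(TBSO)phenyl]-5-TBSO-6-[(2E)-7-TBSO-3,7-dimethyloct-2-en-1-yl]-7-TIPSO-3,4-dihydro-2H-chromen-4-ol (cis) | C/C(=C\Cc1c(O[Si](C(C)C)(C(C)C)C(C)C)cc2c(c1O[Si](C)(C)C(C)(C)C)[C@H](O)C[C@H](c1ccc(O[Si](C)(C)C(C)(C)C)c(O[Si](C)(C)C(C)(C)C)c1)O2)CCCC(C)(C)O[Si](C)(C)C(C)(C)C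
F3 | step 11 | (2S)-2-[3,4-bis(TBSO)phenyl]-5-TBSO-6-[(2E)-7-TBSO-3,7-dimethyloct-2-en-1-yl]-7-TIPSO-4-(trimethylsilyloxy)-2H-chromene | C/C(=C\Cc1c(O[Si](C(C)C)(C(C)C)C(C)C)cc2c(c1O[Si](C)(C)C(C)(C)C)C(O[Si](C)(C)C)=C[C@@H](c1ccc(O[Si](C)(C)C(C)(C)C)c(O[Si](C)(C)C(C)(C)C)c1)O2)CCCC(C)(C)O[Si](C)(C)C(C)(C)C
F4 | step 11 | 3,4-epoxide of F3 with the epoxide oxygen anti to the C2 aryl group and the trimethylsilyloxy group on C4 | C/C(=C\Cc1c(O[Si](C(C)C)(C(C)C)C(C)C)cc2c(c1O[Si](C)(C)C(C)(C)C)[C@]3(O[Si](C)(C)C)O[C@@H]3[C@@H](c1ccc(O[Si](C)(C)C(C)(C)C)c(O[Si](C)(C)C(C)(C)C)c1)O2)CCCC(C)(C)O[Si](C)(C)C(C)(C)C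
F5 | step 7 | 1-[2,6-dihydroxy-4-(triisopropylsilyloxy)phenyl]ethanone | CC(=O)c1c(O)cc(O[Si](C(C)C)(C(C)C)C(C)C)cc1O
F6 | step 7 | 1-{2-[3,4-bis(TBSO)benzyloxy]-6-hydroxy-4-(triisopropylsilyloxy)phenyl}ethanone | CC(=O)c1c(O)cc(O[Si](C(C)C)(C(C)C)C(C)C)cc1OCc1ccc(O[Si](C)(C)C(C)(C)C)c(O[Si](C)(C)C(C)(C)C)c1
F7 | step 7 | lithium phenoxide of F6 | [Li+].CC(=O)c1c([O-])cc(O[Si](C(C)C)(C(C)C)C(C)C)cc1OCc1ccc(O[Si](C)(C)C(C)(C)C)c(O[Si](C)(C)C(C)(C)C)c1
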